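**Retrosynthetic overview**

- Target 13 is opened at the lactone C(=O)–Cα bond and the C(=O)–O bond, giving the acyclic homopropargylic alcohol 12 plus CO. A Pd-catalysed cyclocarbonylation closes the γ-butyrolactone, the only ring made in the route, as the last step.
- Enabling feature: in the butyrolactone ring the ring oxygen and the alkylidene carbon are 1,4-related through CH2–CH, and on the exocyclic C=C the vinylic H is cis to the carbonyl carbon. This is the imprint of a cis addition of an O-bound carbonyl carbon and H across an aryl alkyne.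
- 12 comes from Sonogashira coupling of terminal alkyne 9 with 4-iodo-2-methoxyphenol 10, followed by desilylation.
- 9 comes from aldehyde 8 by Ohira–Bestmann alkynylation. The single stereocentre is set by Evans hydroxymethylation of imide 4, made from acid 1 and auxiliary 2. The imide carbonyl becomes the alkyne carbon and the new CH2OH becomes the lactone CH2O.

Key step: step 9

Remark: 1, 2 and 10 are taken as commercial; the target is read as R at the benzyl-bearing ring carbon with an E exocyclic alkene (aryl trans to the carbonyl).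

**Step 1**
Reactants: 1 3-(3,4-dimethoxyphenyl)propanoic acid; 2 (R)-4-benzyloxazolidin-2-one
Product: 4 (R)-4-benzyl-3-[3-(3,4-dimethoxyphenyl)propanoyl]oxazolidin-2-one, via mixed pivalic anhydride 3 (not isolated)
Conditions: PivCl, Et3N, THF, −20 °C; then 2, LiCl, −20 °C to rt
Reagents that add atoms: pivaloyl chloride, CC(C)(C)C(Cl)=O (its acyl group is carried only by intermediate 3)
Why: Mixed-anhydride N-acylation of an Evans oxazolidinone, in which the LiCl/Et3N-activated auxiliary should attack the unhindered acyl carbon of 3; no stereocentre is formed.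

**Step 2**
Reactants: 4 (R)-4-benzyl-3-[3-(3,4-dimethoxyphenyl)propanoyl]oxazolidin-2-one
Product: 5 (R)-4-benzyl-3-[(S)-2-(3,4-dimethoxybenzyl)-3-hydroxypropanoyl]oxazolidin-2-one
Conditions: TiCl4, i-Pr2NEt, CH2Cl2, 0 °C; then 1,3,5-trioxane, TiCl4, 0 °C
Reagents that add atoms: 1,3,5-trioxane, C1OCOCO1
Why: Evans titanium-enolate hydroxymethylation, in which the chelated Z-enolate should be attacked by the TiCl4-activated formaldehyde equivalent on the face opposite the C4 benzyl group of the auxiliary, setting the new α-stereocentre as S.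

**Step 3**
Reactants: 5 (R)-4-benzyl-3-[(S)-2-(3,4-dimethoxybenzyl)-3-hydroxypropanoyl]oxazolidin-2-one
Product: 6 (R)-4-benzyl-3-[(S)-3-[(tert-butyldimethylsilyl)oxy]-2-(3,4-dimethoxybenzyl)propanoyl]oxazolidin-2-one
Conditions: TBSCl, imidazole, DMF, 0 °C to rt
Reagents that add atoms: tert-butyldimethylsilyl chloride, CC(C)(C)[Si](C)(C)Cl
Why: Standard silylation of a primary alcohol, which differentiates the two future CH2O arms and should leave the stereocentre untouched.

**Step 4**
Reactants: 6 (R)-4-benzyl-3-[(S)-3-[(tert-butyldimethylsilyl)oxy]-2-(3,4-dimethoxybenzyl)propanoyl]oxazolidin-2-one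
Product: 7 (R)-3-[(tert-butyldimethylsilyl)oxy]-2-(3,4-dimethoxybenzyl)propan-1-ol
Conditions: LiBH4, MeOH (1.1 equiv), THF, 0 °C
Reagents that add atoms: none
Why: Reductive cleavage of the N-acyl oxazolidinone at the exocyclic carbonyl by LiBH4 should give the primary alcohol and release the auxiliary, with the stereocentre unchanged in space (the descriptor becomes R by priority only).

**Step 5**
Reactants: 7 (R)-3-[(tert-butyldimethylsilyl)oxy]-2-(3,4-dimethoxybenzyl)propan-1-ol
Product: 8 (S)-3-[(tert-butyldimethylsilyl)oxy]-2-(3,4-dimethoxybenzyl)propanal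
Conditions: Dess–Martin periodinane, CH2Cl2, 0 °C to rt; used crude
Reagents that add atoms: none
Why: Dess–Martin oxidation is non-basic, so the α-stereocentre of the aldehyde should be preserved when the crude product is carried on directly.

**Step 6**
Reactants: 8 (S)-3-[(tert-butyldimethylsilyl)oxy]-2-(3,4-dimethoxybenzyl)propanal
Product: 9 (R)-tert-butyl{[2-(3,4-dimethoxybenzyl)but-3-yn-1-yl]oxy}dimethylsilane
Conditions: dimethyl (1-diazo-2-oxopropyl)phosphonate, K2CO3, MeOH, 0 °C to rt
Reagents that add atoms: dimethyl (1-diazo-2-oxopropyl)phosphonate, CC(=O)C(=[N+]=[N-])P(=O)(OC)OC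
Why: Seyferth–Gilbert homologation in the Ohira–Bestmann variant, in which the diazomethylphosphonate anion generated by methanolysis should add to the aldehyde and the alkylidene carbene rearrange to the terminal alkyne at 0 °C faster than the α-centre enolises.

**Step 7**
Reactants: 9 (R)-tert-butyl{[2-(3,4-dimethoxybenzyl)but-3-yn-1-yl]oxy}dimethylsilane; 10 4-iodo-2-methoxyphenol
Product: 11 (R)-4-{4-[(tert-butyldimethylsilyl)oxy]-3-(3,4-dimethoxybenzyl)but-1-yn-1-yl}-2-methoxyphenol
Conditions: PdCl2(PPh3)2 (3 mol %), CuI (6 mol %), Et3N, THF, 45 °C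
Reagents that add atoms: none
Why: Sonogashira coupling of a terminal alkyne with an aryl iodide tolerates the free phenol and the silyl ether and does not touch the propargylic stereocentre.

**Step 8**
Reactants: 11 (R)-4-{4-[(tert-butyldimethylsilyl)oxy]-3-(3,4-dimethoxybenzyl)but-1-yn-1-yl}-2-methoxyphenol
Product: 12 (R)-4-[3-(3,4-dimethoxybenzyl)-4-hydroxybut-1-yn-1-yl]-2-methoxyphenol
Conditions: TBAF, THF, 0 °C to rt
Reagents that add atoms: none
Why: Fluoride-mediated desilylation should free the primary homopropargylic alcohol without affecting the alkyne, the aryl ethers or the stereocentre.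

**Step 9**
Reactants: 12 (R)-4-[3-(3,4-dimethoxybenzyl)-4-hydroxybut-1-yn-1-yl]-2-methoxyphenol
Product: 13 (R,E)-4-(3,4-dimethoxybenzyl)-3-(4-hydroxy-3-methoxybenzylidene)dihydrofuran-2(3H)-one
Conditions: PdCl2(PPh3)2 (5 mol %), SnCl2 (5 mol %), CO (7 atm), MeCN, 75 °C
Reagents that add atoms: carbon monoxide, [C-]#[O+]
Why: Under CO the primary hydroxyl of 12 should be carbonylated at divalent palladium to an alkoxycarbonylpalladium chloride; the tethered aryl alkyne then inserts cis into the Pd–C(=O)O bond, so that the carbonyl carbon bonds to the alkyne carbon next to the stereocentre and closes the lactone, and HCl protonolysis of the vinyl–Pd bond with retention returns the catalyst. The closest known reaction type is the Norton-type Pd-catalysed cyclocarbonylation of homopropargylic alcohols to α-methylene- and (E)-α-alkylidene-γ-butyrolactones. The five-membered ring closes in the 5-exo-dig mode, because the 6-endo alternative would place a trans double bond in a six-membered ring. No new stereocentre is formed and the existing R centre is a spectator; the E geometry follows from cis addition of the acyl carbon and, after retentive protonolysis, hydrogen across the triple bond, which leaves the aryl group trans to the carbonyl. The step needs carbonylation to outrun 5-endo-dig attack of the hydroxyl on the palladium-bound alkyne and needs the phenol to stay out: CO pressure with phosphine and SnCl3 ligands keeps palladium a poor π-acid, and an aryloxycarbonyl palladium species formed reversibly at the phenol cannot reach the para alkyne.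

**Compound list**

1 | 3-(3,4-dimethoxyphenyl)propanoic acid | COc1ccc(CCC(=O)O)cc1OC | starting material
2 | (R)-4-benzyloxazolidin-2-one | O=C1N[C@H](Cc2ccccc2)CO1 | starting material
3 | 3-(3,4-dimethoxyphenyl)propanoic pivalic anhydride | COc1ccc(CCC(=O)OC(=O)C(C)(C)C)cc1OC | intermediate
4 | (R)-4-benzyl-3-[3-(3,4-dimethoxyphenyl)propanoyl]oxazolidin-2-one | COc1ccc(CCC(=O)N2[C@H](Cc3ccccc3)COC2=O)cc1OC | intermediate
5 | (R)-4-benzyl-3-[(S)-2-(3,4-dimethoxybenzyl)-3-hydroxypropanoyl]oxazolidin-2-one | O=C(N1[C@H](Cc2ccccc2)COC1=O)[C@H](CO)Cc1ccc(OC)c(OC)c1 | intermediate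
6 | (R)-4-benzyl-3-[(S)-3-[(tert-butyldimethylsilyl)oxy]-2-(3,4-dimethoxybenzyl)propanoyl]oxazolidin-2-one | O=C(N1[C@H](Cc2ccccc2)COC1=O)[C@H](CO[Si](C)(C)C(C)(C)C)Cc1ccc(OC)c(OC)c1 | intermediate
7 | (R)-3-[(tert-butyldimethylsilyl)oxy]-2-(3,4-dimethoxybenzyl)propan-1-ol | OC[C@H](CO[Si](C)(C)C(C)(C)C)Cc1ccc(OC)c(OC)c1 | intermediate
8 | (S)-3-[(tert-butyldimethylsilyl)oxy]-2-(3,4-dimethoxybenzyl)propanal | O=C[C@H](CO[Si](C)(C)C(C)(C)C)Cc1ccc(OC)c(OC)c1 | intermediate
9 | (R)-tert-butyl{[2-(3,4-dimethoxybenzyl)but-3-yn-1-yl]oxy}dimethylsilane | C#C[C@H](CO[Si](C)(C)C(C)(C)C)Cc1ccc(OC)c(OC)c1 | intermediate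
10 | 4-iodo-2-methoxyphenol | COc1cc(I)ccc1O | starting material
11 | (R)-4-{4-[(tert-butyldimethylsilyl)oxy]-3-(3,4-dimethoxybenzyl)but-1-yn-1-yl}-2-methoxyphenol | COc1cc(C#C[C@H](CO[Si](C)(C)C(C)(C)C)Cc2ccc(OC)c(OC)c2)ccc1O | intermediate
12 | (R)-4-[3-(3,4-dimethoxybenzyl)-4-hydroxybut-1-yn-1-yl]-2-methoxyphenol | COc1cc(C#C[C@H](CO)Cc2ccc(OC)c(OC)c2)ccc1O | intermediate
13 | (R,E)-4-(3,4-dimethoxybenzyl)-3-(4-hydroxy-3-methoxybenzylidene)dihydrofuran-2(3H)-one | COc1cc(/C=C2/C(=O)OC[C@@H]2Cc2ccc(OC)c(OC)c2)ccc1O | target

**Totals**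

Total step count: 9. Longest linear sequence: 9 steps (1 to 13).

**Steps most likely to fail**

Step 9. The hydroxyl may attack the palladium-activated, electron-rich aryl alkyne directly (5-endo-dig cycloisomerisation or hydration) before carbonylation, or the α-aryl vinylpalladium intermediate may isomerise and erode the alkene geometry. The fallback sets out from 12 and comes back at 13. It replaces CO by CO2 and palladium by nickel: syn-hydrocarboxylation of the alkyne (Ni(cod)2 cat., CsF, ZnEt2 in excess, CO2 1 atm, MeCN, 60 °C) should place the carboxyl group on the alkyne carbon next to the stereocentre and hydrogen on the aryl-bearing carbon from the same side. Acidic work-up should give (E)-2-[(R)-1-(3,4-dimethoxyphenyl)-3-hydroxypropan-2-yl]-3-(4-hydroxy-3-methoxyphenyl)acrylic acid F1, which should lactonise onto the primary hydroxyl (cat. TsOH, toluene, rt) to 13.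

Step 6. The basic methanol medium may enolise the α-branched aldehyde (loss of enantiopurity) or trigger β-elimination of the silyloxy group before homologation. The fallback sets out from 8 and comes back at 9. It is a Corey–Fuchs sequence: neutral dibromo-olefination (CBr4, PPh3, CH2Cl2, 0 °C) should give (R)-tert-butyl{[4,4-dibromo-2-(3,4-dimethoxybenzyl)but-3-en-1-yl]oxy}dimethylsilane F2, and n-BuLi (2.2 equiv, THF, −78 °C) followed by water should convert it into 9 by Fritsch–Buttenberg–Wiechell rearrangement.

Step 2. The titanium enolate may react incompletely with the formaldehyde source, build oligo(oxymethylene) chains, or lose facial control. The fallback sets out from 4 and comes back at 5. The same enolate (TiCl4, i-Pr2NEt, CH2Cl2, 0 °C) is alkylated with benzyl chloromethyl ether, an electrophile with established selectivity anti to the auxiliary benzyl group, to give (R)-4-benzyl-3-[(S)-3-(benzyloxy)-2-(3,4-dimethoxybenzyl)propanoyl]oxazolidin-2-one F3. Hydrogenolysis (H2, Pd/C, EtOAc, rt) should then give 5.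

**Further compounds**

F1 | step 9 | (E)-2-[(R)-1-(3,4-dimethoxyphenyl)-3-hydroxypropan-2-yl]-3-(4-hydroxy-3-methoxyphenyl)acrylic acid | OC(=O)/C(=C/c1ccc(O)c(OC)c1)[C@H](CO)Cc1ccc(OC)c(OC)c1
F2 | step 6 | (R)-tert-butyl{[4,4-dibromo-2-(3,4-dimethoxybenzyl)but-3-en-1-yl]oxy}dimethylsilane | BrC(Br)=C[C@H](CO[Si](C)(C)C(C)(C)C)Cc1ccc(OC)c(OC)c1
F3 | step 2 | (R)-4-benzyl-3-[(S)-3-(benzyloxy)-2-(3,4-dimethoxybenzyl)propanoyl]oxazolidin-2-one | O=C(N1[C@H](Cc2ccccc2)COC1=O)[C@H](COCc1ccccc1)Cc1ccc(OC)c(OC)c1
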